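At 3.4 h, the first reading of Wednesday's run, the flask holds 1.7 mM of target; by 14 h it holds 27.1 mM.

| flask | substrate | partner | free catalyst | time |
|---|---|---|---|---|
| Wednesday's | 100 mM | 120 mM | 0.500 mM |  |
| Monday's | 40.0 mM | 60.0 mM | 0.500 mM |  |
| Sunday's | 100 mM | 240 mM | 0.500 mM |  |
| Friday's | 100 mM | 120 mM | 0.250 mM |  |
| Thursday's | 100 mM | 120 mM | 0.0770 mM | 17 h |

| run | time / h | [target] / mM |
|---|---|---|
| Wednesday's run | 3.4 | 1.7 |
| Wednesday's run | 6.8 | 6.6 |
| Wednesday's run | 10 | 13.7 |
| Wednesday's run | 14 | 27.1 |
| Wednesday's run | 17 | 39.0 |
| Monday's run | 3.4 | 0.2 |
| Monday's run | 6.8 | 0.1 |
| Monday's run | 10 | 1.7 |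
| Monday's run | 14 | 2.9 |
| Monday's run | 17 | 3.7 |
| Sunday's run | 3.4 | 4.5 |
| Sunday's run | 6.8 | 13.4 |
| Sunday's run | 10 | 29.3 |
| Sunday's run | 14 | 56.8 |
| Sunday's run | 17 | 73.5 |
| Friday's run | 3.4 | 1.8 |
| Friday's run | 6.8 | 5.1 |
| Friday's run | 10 | 10.3 |
| Friday's run | 14 | 20.3 |
| Friday's run | 17 | 31.6 |

(each reading ± 0.3 mM)

- Overall: substrate + partner -> target, with free catalyst as catalyst.
- Constant volume, constant temperature.
- The analysis sees a species whether free or bound.
- An order is taken over about fifteen percent of the charge, up and down.

* reaction order in [free catalyst] at the outset, round the charge of the Wednesday's run, defined at two percent of the substrate turned into target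
* reaction order in [substrate] at the outset, round the charge of the Wednesday's run, defined at two percent of the substrate turned into target (one fixed amount of target, the same in the runs compared)
* the Monday's run starts with 60.0 mM less of substrate and of partner than the Wednesday's run, and with no target. Compared where both hold the same amount of substrate, once fifteen percent of what the Monday's run was charged with has turned into target, is the Monday's run faster, slower or alike (within a tenth)?
* target in the Thursday's run at 17 h, as a share of the substrate charged

**What does Wednesday's curve say at its two ends?**

Over the first stretch, target comes at 0.500 mM h⁻¹ on average. Between 10 h and 14 h it comes at 3.35 mM h⁻¹, faster than at the opening, though substrate has been used. I read that as two routes: one that needs no target, and a target-fed one (autocatalysis).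

**How do you join the ends?**

With a straight line of rate against target through those two stretches. Its slope is 0.146 h⁻¹, and at zero target it gives 0.376 mM h⁻¹. Dividing the second by the first gives the handover amount, 2.58 mM: the amount of target at which the target-fed part of the rate equals the part present without target.

**But that line ignores the substrate used, doesn't it?**

Yes. 27.1 mM of 100 mM has gone by 14 h, so this is a rough reading.

**What is it worth for the catalyst order?**

At 2.00 mM of target, the part without target has the share 56.3%. Friday's and Wednesday's runs differ in catalyst. If they grow alike, their ratio at one clock time is the ratio of their opening rates. At 10 h that ratio gives an opening order of 0.412. My order at fixed target is therefore 0.232.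

**And Thursday's run?**

Its opening rate scales by 0.463. Its handover becomes 1.19 mM, and Wednesday's final reading scales to 18.1% of the charge.

The forecast broadly agrees with me: it gives 0.2 (0.05 to 0.4) and 16% (10% to 22%), ranges that hold my 0.232 and 18.1%, though both its central values are lower than mine . For the substrate order it gives 0.85 (0.6 to 1.2), and it calls Monday's run slower. Its ground is “so there is an induction period, not plain autocatalysis”.

The simulation gives 0.29 for the catalyst order, above the forecast's value. It gives 1.0 for the substrate order, Monday's run slower, and 20.5% for Thursday's run.

    2 free catalyst ⇌ catalyst dimer, settled at all times (1.700 × 10⁵ M⁻¹)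
    free catalyst + substrate + partner → target + free catalyst (9936 M⁻² h⁻¹)
    2 partner ⇌ idle reagent dimer, settled at all times (290.0 M⁻¹)
    substrate + partner + target → 2 target (150.1 M⁻² h⁻¹)

In Wednesday's run, the step of free catalyst with substrate and partner led while target stood below the handover reading of 2.58 mM, passed near 4.01 h, with 92.6% of the catalyst held as catalyst dimer. Above that amount the target-fed step led, taking Wednesday's run to a quarter of its substrate at 13.5 h, while in Thursday's run, with its handover scaled to 1.19 mM, the same two steps brought target to 20.5% of the substrate charged at 17 h.

The runs were computed on assumed constants; the scatter is artificial.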